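**Strategy.** The route rests on disconnecting the O1–C2 bond of the oxolane ring (O1, C2 aryl, C3 CH2OH, C4 aroyl, C5 H2). C2 is a benzylic carbon para to a methoxy group, and the oxygen on C5 can reach it through a five-membered transition state, so an open-chain aryl ketone in which C2 is still a methylene can be closed by anodic C–H/O–H coupling. That one operation forms the ring, the O1–C2 bond and the C2 stereocentre. Its precursor is a tris(triisopropylsilyl)-protected (2S,3R)-1,4-diaryl-2-(hydroxymethyl)-3-(silyloxymethyl)butan-1-one, assembled from an (R)-β-benzyl-γ-butyrolactone (Stobbe condensation, asymmetric hydrogenation), an aryllithium and formaldehyde. Fluoride then frees the three hydroxyls.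

Key step: step 11

**Remarks on the chemistry**
- Ring locants used throughout: O1, C2 (aryl), C3 (CH2OH), C4 (aroyl), C5. The target is (2S,3R,4S), that is 2,3-trans and 3,4-trans.
- Assumption: the (S,S) enantiomers of the two chiral ligands (steps 2 and 10) are taken to give the configurations drawn; should either sense of induction prove opposite, the antipodal ligand is used with no other change.
- C3 is set in step 2 and C4 in step 10, each by a chiral catalyst; C2 is set in step 11 by the substrate. C4 is also the thermodynamically preferred epimer, and the basic medium of step 12 maintains it.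
- The phenol of the aldehyde is carried as a benzyl ether through the methoxide-mediated Stobbe step, which an aryl silyl ether would not survive. It is exchanged for silicon at the lactone stage, where hydrogenolysis is harmless; a benzyl ether removed at the end would endanger the benzylic C2–O1 bond and the aryl ketone.
- Triisopropylsilyl is used on all three oxygens in place of a smaller silyl group, because it resists transfer to the neighbouring free hydroxyl and attack at silicon in the arene radical cation.
- The silyl ether on the C3 oxygen also keeps the ketone from closing to a cyclic hemiketal, which would remove the deactivation of the aroyl ring on which the chemoselectivity of step 11 depends.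
- The lactone is turned into the ketone through its N-methoxy-N-methylamide so that the aryllithium adds once only.
- Compound 1 is commercially available; it can also be made from isovanillin with benzyl bromide and K2CO3.
- (S,S)-Et-DuPhos is 1,2-bis[(2S,5S)-2,5-diethylphospholan-1-yl]benzene. The bipyridine ligand of step 10 is (S,S)-6,6'-bis(1-hydroxy-2,2-dimethylpropyl)-2,2'-bipyridine.

**Route**

Step 1
Reactants: 1 3-(benzyloxy)-4-methoxybenzaldehyde; 2 dimethyl succinate
Product: 3 (E)-4-[3-(benzyloxy)-4-methoxyphenyl]-3-(methoxycarbonyl)but-3-enoic acid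
Conditions: NaOMe (2.2 equiv), MeOH, reflux; then aq HCl
Reagents that add atoms: none
Why: Stobbe condensation, in which the succinate enolate adds to the aldehyde and irreversible formation of the half-ester carboxylate drives the reaction to the E-arylidene succinate, the benzyl ether being inert to hot methoxide.

Step 2
Reactants: 3 (E)-4-[3-(benzyloxy)-4-methoxyphenyl]-3-(methoxycarbonyl)but-3-enoic acid
Product: 4 (R)-4-[3-(benzyloxy)-4-methoxyphenyl]-3-(methoxycarbonyl)butanoic acid
Conditions: [Rh(cod)((S,S)-Et-DuPhos)]BF4 (1 mol%), NaOMe (0.1 equiv), H2 (5 bar), MeOH, rt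
Reagents that add atoms: none
Why: Rhodium-catalysed asymmetric hydrogenation of an itaconate-type half-ester, in which carboxylate and alkene chelate the cationic bisphospholane complex so that H2 is delivered to one face and the future C3 is set as (R), while the homogeneous catalyst leaves the benzyl ether alone.

Step 3
Reactants: 4 (R)-4-[3-(benzyloxy)-4-methoxyphenyl]-3-(methoxycarbonyl)butanoic acid
Product: 6 (R)-4-[3-(benzyloxy)-4-methoxybenzyl]dihydrofuran-2(3H)-one, via hydroxy acid 5 (not isolated)
Conditions: KOH (1 equiv), EtOH; CaCl2, NaBH4, EtOH, −10 °C to rt; then 2 M HCl, rt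
Reagents that add atoms: none
Why: Chemoselective borohydride reduction, in which Ca(BH4)2 formed in the flask reduces the methyl ester but not the potassium carboxylate and acidification closes hydroxy acid 5 to the five-membered lactone, the cold and only weakly basic medium sparing the stereocentre.

Step 4
Reactants: 6 (R)-4-[3-(benzyloxy)-4-methoxybenzyl]dihydrofuran-2(3H)-one
Product: 7 (R)-4-(3-hydroxy-4-methoxybenzyl)dihydrofuran-2(3H)-one
Conditions: H2 (1 atm), Pd/C (10%), EtOAc, rt
Reagents that add atoms: none
Why: Hydrogenolysis of the benzyl aryl ether over palladium on carbon, carried out here because the lactone holds no ketone and no other benzylic C–O bond.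

Step 5
Reactants: 7 (R)-4-(3-hydroxy-4-methoxybenzyl)dihydrofuran-2(3H)-one
Product: 8 (R)-4-hydroxy-3-(3-hydroxy-4-methoxybenzyl)-N-methoxy-N-methylbutanamide
Conditions: Me(MeO)NH·HCl (3 equiv), AlMe3 (3 equiv), CH2Cl2, 0 °C to rt; aq KNaC4H4O6 work-up; used crude
Reagents that add atoms: N,O-dimethylhydroxylamine hydrochloride, CNOC.Cl
Why: Weinreb amide formation by aluminium-amide aminolysis of the lactone, one extra equivalent being taken up by the phenol and the stereocentre β to the carbonyl remaining untouched.

Step 6
Reactants: 8 (R)-4-hydroxy-3-(3-hydroxy-4-methoxybenzyl)-N-methoxy-N-methylbutanamide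
Product: 9 (R)-N-methoxy-N-methyl-3-[4-methoxy-3-(triisopropylsilyloxy)benzyl]-4-(triisopropylsilyloxy)butanamide
Conditions: TIPSCl (2.5 equiv), imidazole (5 equiv), DMAP (cat.), DMF, rt
Reagents that add atoms: triisopropylsilyl chloride (TIPSCl), CC(C)[Si](Cl)(C(C)C)C(C)C
Why: Silylation with silyl chloride and imidazole caps the phenol and the primary alcohol in one operation and thereby also blocks relactonisation of the hydroxy amide.

Step 7
Reactants: 10 5-bromo-2-methoxyphenol
Product: 11 (5-bromo-2-methoxyphenoxy)triisopropylsilane
Conditions: TIPSCl (1.2 equiv), imidazole (2.5 equiv), DMF, rt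
Reagents that add atoms: triisopropylsilyl chloride (TIPSCl), CC(C)[Si](Cl)(C(C)C)C(C)C
Why: Silylation of the phenol makes the bromide fit for bromine–lithium exchange and gives the group that is shed with the others at the end.

Step 8
Reactants: 11 (5-bromo-2-methoxyphenoxy)triisopropylsilane (1.5 equiv); 9 (R)-N-methoxy-N-methyl-3-[4-methoxy-3-(triisopropylsilyloxy)benzyl]-4-(triisopropylsilyloxy)butanamide
Product: 13 (R)-1-[4-methoxy-3-(triisopropylsilyloxy)phenyl]-3-[4-methoxy-3-(triisopropylsilyloxy)benzyl]-4-(triisopropylsilyloxy)butan-1-one, via aryllithium 12 (not isolated)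
Conditions: n-BuLi (1.45 equiv), THF, −78 °C; then 9, −78 to −30 °C; aq NH4Cl
Reagents that add atoms: none
Why: Bromine–lithium exchange followed by Weinreb ketone synthesis, in which the N-methoxy-N-methylamide accepts a single aryllithium and releases the ketone only on work-up, lithium sitting meta to the silyloxy group so that no silyl migration can occur.

Step 9
Reactants: 13 (R)-1-[4-methoxy-3-(triisopropylsilyloxy)phenyl]-3-[4-methoxy-3-(triisopropylsilyloxy)benzyl]-4-(triisopropylsilyloxy)butan-1-one
Product: 14 [(1Z,3R)-1-[4-methoxy-3-(triisopropylsilyloxy)phenyl]-3-[4-methoxy-3-(triisopropylsilyloxy)benzyl]-4-(triisopropylsilyloxy)but-1-en-1-yl]oxy(trimethyl)silane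
Conditions: TMSOTf (1.3 equiv), Et3N (2 equiv), CH2Cl2, 0 °C; pentane/cold aq NaHCO3 work-up; used crude
Reagents that add atoms: trimethylsilyl trifluoromethanesulfonate (TMSOTf), C[Si](C)(C)OS(=O)(=O)C(F)(F)F
Why: Silyl enol ether formation by soft enolisation at the only enolisable position, an aryl alkyl ketone giving the Z isomer in which the side chain avoids the aryl group, while the triisopropylsilyl ethers are inert to the silyl triflate and amine at this temperature.

Step 10
Reactants: 14 [(1Z,3R)-1-[4-methoxy-3-(triisopropylsilyloxy)phenyl]-3-[4-methoxy-3-(triisopropylsilyloxy)benzyl]-4-(triisopropylsilyloxy)but-1-en-1-yl]oxy(trimethyl)silane; 15 formaldehyde (commercial aqueous solution)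
Product: 16 (2S,3R)-2-(hydroxymethyl)-1-[4-methoxy-3-(triisopropylsilyloxy)phenyl]-3-[4-methoxy-3-(triisopropylsilyloxy)benzyl]-4-(triisopropylsilyloxy)butan-1-one (key-step precursor)
Conditions: Sc(OTf)3 (10 mol%), (S,S)-6,6'-bis(1-hydroxy-2,2-dimethylpropyl)-2,2'-bipyridine (12 mol%), aq CH2O (35%, 5 equiv), DME/H2O 9:1, −20 °C
Reagents that add atoms: none
Why: Catalytic asymmetric hydroxymethylation of a silicon enolate with aqueous formaldehyde (a Mukaiyama aldol under a chiral scandium tris(triflate)–bipyridine complex), in which the water-tolerant Lewis acid activates formaldehyde and the ligand shields one face of the Z-enol silane, so that the future C4 is set as (2S) under catalyst control, the neighbouring C3 centre with its two CH2 substituents of similar size exerting little bias of its own, and the neutral cold medium sparing the product from dehydration and retro-aldol cleavage.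

Step 11
Reactants: 16 (2S,3R)-2-(hydroxymethyl)-1-[4-methoxy-3-(triisopropylsilyloxy)phenyl]-3-[4-methoxy-3-(triisopropylsilyloxy)benzyl]-4-(triisopropylsilyloxy)butan-1-one
Product: 18 (2S,3R,4S)-2-[4-methoxy-3-(triisopropylsilyloxy)phenyl]-4-[4-methoxy-3-(triisopropylsilyloxy)benzoyl]-3-[(triisopropylsilyloxy)methyl]oxolane, via benzylic cation 17 (not isolated)
Conditions: undivided cell, graphite anode, Pt cathode, Bu4NClO4 (0.1 M), CH2Cl2/(CF3)2CHOH 4:1, constant current (2 mA cm−2), 2.1 F mol−1, 0 °C
Reagents that add atoms: none
Why: The 4-methoxy-3-silyloxybenzyl ring of 16 is the most easily oxidised site, so the anode removes one electron from it, the C2 benzylic proton is lost, and a second electron transfer gives the para-methoxy-stabilised cation 17, which the C5 hydroxyl traps to form O1–C2 while the cathode turns the two protons into H2. The closest known reaction type is the anodic (or quinone-mediated) dehydrogenative benzylic etherification of para-methoxyalkylarenes by a tethered alcohol. The oxolane ring closes in the 5-exo-trig mode, the oxygen attacking a cationic carbon whose quinone-methide-type double bond lies outside the new ring. The new C2 stereocentre is set under substrate control by C3: the aryl group settles anti to the C3 silyloxymethyl group in an envelope transition state, and since the electron-rich benzylic ether can re-ionise in the weakly acidic anolyte, the more stable 2,3-trans isomer should accumulate, C4 remaining as set in step 10. The step needs chemoselectivity between two arenes with the same substituents, which is secured by the para carbonyl that raises the oxidation potential of the aroyl ring and disfavours its Friedel–Crafts attack on 17, and it must stop at the ether stage, for which the charge is limited to little more than 2 F per mole. Hexafluoroisopropanol, a fluoride-free electrolyte and the bulky silyl groups guard the aryl silyl ether against desilylation of the radical cation, and the platinum cathode reduces protons in preference to the ketone.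

Step 12
Reactants: 18 (2S,3R,4S)-2-[4-methoxy-3-(triisopropylsilyloxy)phenyl]-4-[4-methoxy-3-(triisopropylsilyloxy)benzoyl]-3-[(triisopropylsilyloxy)methyl]oxolane
Product: 19 (2S,3R,4S)-2-(3-hydroxy-4-methoxyphenyl)-4-(3-hydroxy-4-methoxybenzoyl)-3-(hydroxymethyl)oxolane (CNP0234761.1)
Conditions: Bu4NF (4 equiv), THF, 0 °C to rt; aq NH4Cl
Reagents that add atoms: none
Why: Fluoride-mediated desilylation of the two aryl and the one primary alkyl silyl ether, in which the phenoxide-buffered basic medium can only hold the enolisable C4 at its thermodynamically preferred all-trans configuration, while C2 and C3 carry no acidic hydrogen and the phenoxide meta to C2 cannot open the benzylic ether.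

**Compound list**

1 | 3-(benzyloxy)-4-methoxybenzaldehyde (O-benzylisovanillin) | O=Cc1ccc(OC)c(OCc2ccccc2)c1 | starting material
2 | dimethyl succinate | COC(=O)CCC(=O)OC | starting material
3 | (E)-4-[3-(benzyloxy)-4-methoxyphenyl]-3-(methoxycarbonyl)but-3-enoic acid | COC(=O)/C(CC(=O)O)=C/c1ccc(OC)c(OCc2ccccc2)c1 | intermediate
4 | (R)-4-[3-(benzyloxy)-4-methoxyphenyl]-3-(methoxycarbonyl)butanoic acid | COC(=O)[C@@H](CC(=O)O)Cc1ccc(OC)c(OCc2ccccc2)c1 | intermediate
5 | (R)-3-[3-(benzyloxy)-4-methoxybenzyl]-4-hydroxybutanoic acid (present as its carboxylate) | OC[C@@H](CC(=O)O)Cc1ccc(OC)c(OCc2ccccc2)c1 | intermediate (not isolated)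
6 | (R)-4-[3-(benzyloxy)-4-methoxybenzyl]dihydrofuran-2(3H)-one | O=C1C[C@@H](Cc2ccc(OC)c(OCc3ccccc3)c2)CO1 | intermediate
7 | (R)-4-(3-hydroxy-4-methoxybenzyl)dihydrofuran-2(3H)-one | O=C1C[C@@H](Cc2ccc(OC)c(O)c2)CO1 | intermediate
8 | (R)-4-hydroxy-3-(3-hydroxy-4-methoxybenzyl)-N-methoxy-N-methylbutanamide | CON(C)C(=O)C[C@@H](Cc1ccc(OC)c(O)c1)CO | intermediate
9 | (R)-N-methoxy-N-methyl-3-[4-methoxy-3-(triisopropylsilyloxy)benzyl]-4-(triisopropylsilyloxy)butanamide | CON(C)C(=O)C[C@@H](Cc1ccc(OC)c(O[Si](C(C)C)(C(C)C)C(C)C)c1)CO[Si](C(C)C)(C(C)C)C(C)C | intermediate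
10 | 5-bromo-2-methoxyphenol | COc1ccc(Br)cc1O | starting material
11 | (5-bromo-2-methoxyphenoxy)triisopropylsilane | COc1ccc(Br)cc1O[Si](C(C)C)(C(C)C)C(C)C | intermediate
12 | [4-methoxy-3-(triisopropylsilyloxy)phenyl]lithium | [Li]c1ccc(OC)c(O[Si](C(C)C)(C(C)C)C(C)C)c1 | intermediate (not isolated)
13 | (R)-1-[4-methoxy-3-(triisopropylsilyloxy)phenyl]-3-[4-methoxy-3-(triisopropylsilyloxy)benzyl]-4-(triisopropylsilyloxy)butan-1-one | COc1ccc(C(=O)C[C@@H](Cc2ccc(OC)c(O[Si](C(C)C)(C(C)C)C(C)C)c2)CO[Si](C(C)C)(C(C)C)C(C)C)cc1O[Si](C(C)C)(C(C)C)C(C)C | intermediate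
14 | [(1Z,3R)-1-[4-methoxy-3-(triisopropylsilyloxy)phenyl]-3-[4-methoxy-3-(triisopropylsilyloxy)benzyl]-4-(triisopropylsilyloxy)but-1-en-1-yl]oxy(trimethyl)silane (Z-trimethylsilyl enol ether of 13) | C[Si](C)(C)O/C(=C\[C@@H](Cc1ccc(OC)c(O[Si](C(C)C)(C(C)C)C(C)C)c1)CO[Si](C(C)C)(C(C)C)C(C)C)c1ccc(OC)c(O[Si](C(C)C)(C(C)C)C(C)C)c1 | intermediate
15 | formaldehyde (commercial aqueous solution) | C=O | starting material
16 | (2S,3R)-2-(hydroxymethyl)-1-[4-methoxy-3-(triisopropylsilyloxy)phenyl]-3-[4-methoxy-3-(triisopropylsilyloxy)benzyl]-4-(triisopropylsilyloxy)butan-1-one (key-step precursor) | COc1ccc(C(=O)[C@H](CO)[C@H](CO[Si](C(C)C)(C(C)C)C(C)C)Cc2ccc(OC)c(O[Si](C(C)C)(C(C)C)C(C)C)c2)cc1O[Si](C(C)C)(C(C)C)C(C)C | intermediate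
17 | para-methoxy-stabilised benzylic cation derived from 16 (cationic centre at the future C2) | COc1ccc(C(=O)[C@H](CO)[C@H](CO[Si](C(C)C)(C(C)C)C(C)C)[CH+]c2ccc(OC)c(O[Si](C(C)C)(C(C)C)C(C)C)c2)cc1O[Si](C(C)C)(C(C)C)C(C)C | intermediate (not isolated)
18 | (2S,3R,4S)-2-[4-methoxy-3-(triisopropylsilyloxy)phenyl]-4-[4-methoxy-3-(triisopropylsilyloxy)benzoyl]-3-[(triisopropylsilyloxy)methyl]oxolane (tris-silyl ether of the target) | COc1ccc(C(=O)[C@@H]2CO[C@H](c3ccc(OC)c(O[Si](C(C)C)(C(C)C)C(C)C)c3)[C@H]2CO[Si](C(C)C)(C(C)C)C(C)C)cc1O[Si](C(C)C)(C(C)C)C(C)C | intermediate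
19 | (2S,3R,4S)-2-(3-hydroxy-4-methoxyphenyl)-4-(3-hydroxy-4-methoxybenzoyl)-3-(hydroxymethyl)oxolane (CNP0234761.1) | COc1ccc(C(=O)[C@@H]2CO[C@H](c3ccc(OC)c(O)c3)[C@H]2CO)cc1O | target

**Step count**
Total: 12 steps. Longest linear sequence: 11 steps (steps 1–6 and 8–12); step 7 is a one-step branch.

**Steps most likely to fail**

1. Step 11 (anodic cyclisation). The newly formed benzylic ether may be oxidised further, because its C2–H is also activated. The silyl group may be lost from the arene radical cation, or cation 17 may lose the C3 proton to give a styrene. Fallback, setting out from 16 and returning to the route at 18: the electrode is replaced by a stoichiometric quinone. DDQ (1.1 equiv) in CH2Cl2 over solid NaHCO3 at 0 °C abstracts hydride within the arene–quinone charge-transfer complex, and the C5 hydroxyl closes the ring on the same cation. The oxidant is metered by weight, so no excess charge can reach the product. No new compound is made (F0).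

2. Step 10 (catalytic hydroxymethylation). Hydrolysis of the enol silane back to the ketone may outrun carbon–carbon bond formation at this β-branched nucleophile, and facial control may be eroded if catalyst and C3 centre are mismatched. Fallback, setting out from 13 and returning to the route at 19: kinetic control of C4 is given up in favour of thermodynamic convergence at the end. Ketone 13 is deprotonated with LiN(iPr)2 in THF at −78 °C and the lithium enolate is treated with monomeric formaldehyde (from cracked paraformaldehyde), followed by an AcOH quench at −78 °C. This should give 16 together with the (2R,3R) epimer of 16 F1. The pair is submitted unseparated to the electrolysis of step 11, which should give 18 together with the (2S,3R,4R) epimer of 18 F2. Bu4NF in THF as in step 12 then desilylates both; the C4-epimeric triol F3 is not isolated, because the basic medium epimerises its enolisable C4 through the ketone enolate, so that the mixture should converge on the all-trans ketone 19.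

3. Step 12 (desilylation). The C4 enolate formed in the basic fluoride medium may expel the O1 alkoxide, opening the ring, and the freed C3 hydroxymethyl could then re-close to an isomeric oxolane. Fallback, setting out from 18 and returning at 19: the deprotection is moved from basic to acidic fluoride, so that no enolate is formed while any hydroxyl is free. HF·pyridine buffered with pyridine in THF at 0 °C to rt removes the three silyl groups. Should C4 need correction, it is done beforehand as a separate operation with DBU (0.2 equiv) in dry toluene at rt on fully silylated 18, where an opened enone can only re-close to the same ring. No new compound is made (F0).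

**Further compounds**
F0 | step 11 | none | none
F1 | step 10 | (2R,3R)-2-(hydroxymethyl)-1-[4-methoxy-3-(triisopropylsilyloxy)phenyl]-3-[4-methoxy-3-(triisopropylsilyloxy)benzyl]-4-(triisopropylsilyloxy)butan-1-one (C2 epimer of 16) | COc1ccc(C(=O)[C@@H](CO)[C@H](CO[Si](C(C)C)(C(C)C)C(C)C)Cc2ccc(OC)c(O[Si](C(C)C)(C(C)C)C(C)C)c2)cc1O[Si](C(C)C)(C(C)C)C(C)C
F2 | step 10 | (2S,3R,4R)-2-[4-methoxy-3-(triisopropylsilyloxy)phenyl]-4-[4-methoxy-3-(triisopropylsilyloxy)benzoyl]-3-[(triisopropylsilyloxy)methyl]oxolane (C4 epimer of 18) | COc1ccc(C(=O)[C@H]2CO[C@H](c3ccc(OC)c(O[Si](C(C)C)(C(C)C)C(C)C)c3)[C@H]2CO[Si](C(C)C)(C(C)C)C(C)C)cc1O[Si](C(C)C)(C(C)C)C(C)C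
F3 | step 10 | (2S,3R,4R)-2-(3-hydroxy-4-methoxyphenyl)-4-(3-hydroxy-4-methoxybenzoyl)-3-(hydroxymethyl)oxolane (C4 epimer of the target) | COc1ccc(C(=O)[C@H]2CO[C@H](c3ccc(OC)c(O)c3)[C@H]2CO)cc1O
F0 | step 12 | none | none
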